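**Retrosynthetic overview**

- Feature: in the oxolane ring O1–C2–C3–C4–C5, the 3,4-dimethoxyphenyl donor on C2 and the 3,4,5-trimethoxybenzoyl acceptor (ketone carbon C7') on C4 stand 1,3 to each other across C3 (CH2OH arm, C9). C2–C3–C4 is therefore a latent donor–acceptor cyclopropane and O1–C5 a formaldehyde unit.
- Key disconnection: O1–C2 and C4–C5, a (3+2) annulation of a trans-2-aryl-3-(silyloxymethyl)cyclopropane keto ester with formaldehyde. It closes the only ring to be formed (the oxolane) and sets C2 by inversion.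
- The cyclopropane (bonds C2–C4 and C3–C4, both CH stereocentres) comes from an amine-catalysed Michael-initiated ring closure of 3,4-dimethoxycinnamaldehyde with the α-bromo keto ester. The absolute configuration of C3 originates here.
- Endgame: removal of the ester activator with equilibration of C4 to the trans ketone, then release of the C9 hydroxyl.

Key step: step 5

Assumption: the quaternary carbon of 4, 5, 6 and 9 is drawn as the epimer expected to prevail (aroyl cis to the C9 arm in the cyclopropanes, trans to it in 9). The other epimer would serve equally, because this carbon becomes a planar enolate carbon in steps 5 and 6.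

**Route**

Step 1
Reactants: 1 ethyl 3-oxo-3-(3,4,5-trimethoxyphenyl)propanoate
Product: 2 ethyl 2-bromo-3-oxo-3-(3,4,5-trimethoxyphenyl)propanoate (racemic)
Conditions: NBS (1.05 equiv), NH4OAc (10 mol%), Et2O, 25 °C
Reagents that add atoms: N-bromosuccinimide, O=C1CCC(=O)N1Br
Why: Electrophilic α-bromination of the enol of a β-keto ester, with ammonium acetate speeding enolisation; one equivalent of NBS should stop at the monobromide, and the benzoyl ring, deactivated by its carbonyl group, should not be attacked.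

Step 2
Reactants: 2 ethyl 2-bromo-3-oxo-3-(3,4,5-trimethoxyphenyl)propanoate; 3 (E)-3-(3,4-dimethoxyphenyl)prop-2-enal
Product: 4 ethyl (1R,2S,3R)-2-(3,4-dimethoxyphenyl)-3-formyl-1-(3,4,5-trimethoxybenzoyl)cyclopropane-1-carboxylate (aryl and formyl trans)
Conditions: (S)-α,α-diphenylprolinol trimethylsilyl ether (20 mol%), 2,6-lutidine (1.1 equiv), CH2Cl2, 0 °C
Reagents that add atoms: none
Why: Iminium–enamine cascade (Michael-initiated ring closure) of the kind known for enals with bromomalonates and α-bromo-β-keto esters: the enol of 2 adds to the β-carbon of the iminium ion of 3 on the face away from the CPh2OSiMe3 group (Si face), setting the aryl-bearing carbon (S), and the enamine then displaces bromide in a 3-exo-tet closure that sets the formyl-bearing carbon (R), the E geometry of 3 fixing aryl and formyl trans.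

Step 3
Reactants: 4 ethyl (1R,2S,3R)-2-(3,4-dimethoxyphenyl)-3-formyl-1-(3,4,5-trimethoxybenzoyl)cyclopropane-1-carboxylate
Product: 5 ethyl (1R,2S,3R)-2-(3,4-dimethoxyphenyl)-3-(hydroxymethyl)-1-(3,4,5-trimethoxybenzoyl)cyclopropane-1-carboxylate
Conditions: NaBH4 (0.5 equiv), EtOH/CH2Cl2 (3:7), −78 °C; aq NH4Cl
Reagents that add atoms: none
Why: Chemoselective borohydride reduction of an aldehyde beside a ketone at low temperature, helped by the hindered, electron-rich, α-quaternary aryl ketone; no stereocentre is formed or touched.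

Step 4
Reactants: 5 ethyl (1R,2S,3R)-2-(3,4-dimethoxyphenyl)-3-(hydroxymethyl)-1-(3,4,5-trimethoxybenzoyl)cyclopropane-1-carboxylate
Product: 6 ethyl (1R,2S,3R)-3-[(tert-butyldiphenylsilyl)oxymethyl]-2-(3,4-dimethoxyphenyl)-1-(3,4,5-trimethoxybenzoyl)cyclopropane-1-carboxylate
Conditions: TBDPSCl, imidazole, DMF, 0 → 25 °C
Reagents that add atoms: tert-butyl(chloro)diphenylsilane, CC(C)(C)[Si](Cl)(c1ccccc1)c1ccccc1
Why: Imidazole-promoted silylation of the primary alcohol, run directly after step 3 so that the alcohol cannot cyclise onto a neighbouring carbonyl group; a bulky silyl ether is chosen because, unlike an ester group, its oxygen cannot open the activated cyclopropane as a neighbouring group in step 5.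

Step 5
Reactants: 6 ethyl (1R,2S,3R)-3-[(tert-butyldiphenylsilyl)oxymethyl]-2-(3,4-dimethoxyphenyl)-1-(3,4,5-trimethoxybenzoyl)cyclopropane-1-carboxylate; 7 1,3,5-trioxane
Product: 9 ethyl (2R,3R,4R)-3-[(tert-butyldiphenylsilyl)oxymethyl]-2-(3,4-dimethoxyphenyl)-4-(3,4,5-trimethoxybenzoyl)tetrahydrofuran-4-carboxylate (2,3-cis; ring numbered as in the overview), via formaldehyde 8 (not isolated)
Conditions: Sn(OTf)2 (20 mol%), 4 Å MS, CH2Cl2; 7 (3 equiv) stirred with the catalyst at 25 °C, then 6 added at −20 → 0 °C; Et3N quench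
Reagents that add atoms: none
Why: Proposed new method: Sn(OTf)2 chelates the keto ester of 6 and polarises the C2–C4 bond, formaldehyde oxygen (released from trioxane by the same Lewis acid) attacks benzylic C2 from the side opposite the departing enolate carbon in an SN2-like opening, and the divalent tin enolate at C4 then adds to the O1=C5 oxocarbenium carbon. The closest known reaction is the Lewis-acid (3+2) annulation of 2-arylcyclopropane-1,1-diesters with aldehydes, which runs with inversion at the donor carbon; the extension is the keto ester acceptor combined with formaldehyde. The oxolane closes by aldol-type attack of the exocyclic (enol-exo) tin enolate on the oxocarbenium ion, formally 5-endo-trig at C5, the closure that operates throughout this class of annulation. C2 is set (R) by inversion relative to the untouched C3 centre, which places aryl and silyloxymethyl cis; C4 should form with the aroyl group on the face away from the C3 arm, but this centre is erased in step 6. The step needs bimolecular capture to outrun ionisation of the electron-rich benzylic centre, which would give Cloke–Wilson ring expansion to a dihydrofuran or the 2,3-trans ether; excess formaldehyde, low temperature, the chelating keto ester and the non-participating silyl ether are meant to secure this.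

Step 6
Reactants: 9 ethyl (2R,3R,4R)-3-[(tert-butyldiphenylsilyl)oxymethyl]-2-(3,4-dimethoxyphenyl)-4-(3,4,5-trimethoxybenzoyl)tetrahydrofuran-4-carboxylate
Product: 11 [(2R,3R,4S)-3-[(tert-butyldiphenylsilyl)oxymethyl]-2-(3,4-dimethoxyphenyl)tetrahydrofuran-4-yl](3,4,5-trimethoxyphenyl)methanone (2,3-cis and 3,4-trans), via 4-epi ketone 10 (not isolated)
Conditions: LiCl (3 equiv), H2O (3 equiv), DMSO, 120 °C; then K2CO3 (0.5 equiv), MeOH, 25 °C
Reagents that add atoms: none
Why: Krapcho dealkoxycarbonylation, in which chloride dealkylates the ethyl ester of the non-enolisable β-keto ester, the carboxylate loses CO2 and the enolate is protonated by water; any C4 epimer from kinetic protonation is equilibrated by carbonate to the more stable (4S) ketone with the aroyl group trans to the C3 arm, while C2 and C3 carry no acidic hydrogen and stay fixed.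

Step 7
Reactants: 11 [(2R,3R,4S)-3-[(tert-butyldiphenylsilyl)oxymethyl]-2-(3,4-dimethoxyphenyl)tetrahydrofuran-4-yl](3,4,5-trimethoxyphenyl)methanone
Product: 12 [(2R,3R,4S)-2-(3,4-dimethoxyphenyl)-3-(hydroxymethyl)tetrahydrofuran-4-yl](3,4,5-trimethoxyphenyl)methanone (the target)
Conditions: TBAF, AcOH (1:1), THF, 0 → 25 °C
Reagents that add atoms: none
Why: Fluoride-mediated cleavage of the primary silyl ether, driven by Si–F bond formation; the acetic acid buffer keeps the medium from enolising the β-alkoxy ketone, so no stereocentre is touched.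

**Compound list**

1 | ethyl 3-oxo-3-(3,4,5-trimethoxyphenyl)propanoate | CCOC(=O)CC(=O)c1cc(OC)c(OC)c(OC)c1 | starting material
2 | ethyl 2-bromo-3-oxo-3-(3,4,5-trimethoxyphenyl)propanoate (racemic) | CCOC(=O)C(Br)C(=O)c1cc(OC)c(OC)c(OC)c1 | intermediate
3 | (E)-3-(3,4-dimethoxyphenyl)prop-2-enal | COc1ccc(/C=C/C=O)cc1OC | starting material
4 | ethyl (1R,2S,3R)-2-(3,4-dimethoxyphenyl)-3-formyl-1-(3,4,5-trimethoxybenzoyl)cyclopropane-1-carboxylate | COc1ccc([C@@H]2[C@@H](C=O)[C@]2(C(=O)c3cc(OC)c(OC)c(OC)c3)C(=O)OCC)cc1OC | intermediate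
5 | ethyl (1R,2S,3R)-2-(3,4-dimethoxyphenyl)-3-(hydroxymethyl)-1-(3,4,5-trimethoxybenzoyl)cyclopropane-1-carboxylate | COc1ccc([C@@H]2[C@@H](CO)[C@]2(C(=O)c3cc(OC)c(OC)c(OC)c3)C(=O)OCC)cc1OC | intermediate
6 | ethyl (1R,2S,3R)-3-[(tert-butyldiphenylsilyl)oxymethyl]-2-(3,4-dimethoxyphenyl)-1-(3,4,5-trimethoxybenzoyl)cyclopropane-1-carboxylate | COc1ccc([C@@H]2[C@@H](CO[Si](c4ccccc4)(c5ccccc5)C(C)(C)C)[C@]2(C(=O)c3cc(OC)c(OC)c(OC)c3)C(=O)OCC)cc1OC | intermediate (key-step precursor)
7 | 1,3,5-trioxane | C1OCOCO1 | starting material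
8 | formaldehyde | C=O | intermediate (not isolated)
9 | ethyl (2R,3R,4R)-3-[(tert-butyldiphenylsilyl)oxymethyl]-2-(3,4-dimethoxyphenyl)-4-(3,4,5-trimethoxybenzoyl)tetrahydrofuran-4-carboxylate | COc1ccc([C@@H]2OC[C@](C(=O)c3cc(OC)c(OC)c(OC)c3)(C(=O)OCC)[C@@H]2CO[Si](c4ccccc4)(c5ccccc5)C(C)(C)C)cc1OC | intermediate (key-step product)
10 | [(2R,3R,4R)-3-[(tert-butyldiphenylsilyl)oxymethyl]-2-(3,4-dimethoxyphenyl)tetrahydrofuran-4-yl](3,4,5-trimethoxyphenyl)methanone (4-epi ketone, all-cis) | COc1ccc([C@@H]2OC[C@H](C(=O)c3cc(OC)c(OC)c(OC)c3)[C@@H]2CO[Si](c4ccccc4)(c5ccccc5)C(C)(C)C)cc1OC | intermediate (not isolated)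
11 | [(2R,3R,4S)-3-[(tert-butyldiphenylsilyl)oxymethyl]-2-(3,4-dimethoxyphenyl)tetrahydrofuran-4-yl](3,4,5-trimethoxyphenyl)methanone | COc1ccc([C@@H]2OC[C@@H](C(=O)c3cc(OC)c(OC)c(OC)c3)[C@@H]2CO[Si](c4ccccc4)(c5ccccc5)C(C)(C)C)cc1OC | intermediate
12 | [(2R,3R,4S)-2-(3,4-dimethoxyphenyl)-3-(hydroxymethyl)tetrahydrofuran-4-yl](3,4,5-trimethoxyphenyl)methanone | COc1ccc([C@@H]2OC[C@@H](C(=O)c3cc(OC)c(OC)c(OC)c3)[C@@H]2CO)cc1OC | target

**Step count and risks**

Total steps: 7. Longest linear sequence: 7 steps (1 → 2 → 4 → 5 → 6 → 9 → 11 → 12).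

Most likely to fail, step 5. The benzylic C2–C4 bond of the electron-rich cyclopropane may ionise before formaldehyde is captured. The ketone oxygen would then close to a dihydrofuran (ring expansion), or the cis relation at C2/C3 would be lost. Formaldehyde may also oligomerise on the Lewis acid. The fallback moves the annulation to the established diester manifold, where ring expansion is not available, and installs the aryl ketone afterwards. It sets out from 3 and returns at 11. Enal 3 would be cyclopropanated with diethyl bromomalonate under the conditions of step 2 to give diethyl (2S,3R)-2-(3,4-dimethoxyphenyl)-3-formylcyclopropane-1,1-dicarboxylate F1. Reduction with NaBH4 at −78 °C would give diethyl (2S,3R)-2-(3,4-dimethoxyphenyl)-3-(hydroxymethyl)cyclopropane-1,1-dicarboxylate F2, silylated at once (TBDPSCl, imidazole) to diethyl (2S,3R)-3-[(tert-butyldiphenylsilyl)oxymethyl]-2-(3,4-dimethoxyphenyl)cyclopropane-1,1-dicarboxylate F3. Sn(OTf)2-catalysed annulation with trioxane-derived formaldehyde should then give, with inversion at C2, diethyl (2R,3R)-3-[(tert-butyldiphenylsilyl)oxymethyl]-2-(3,4-dimethoxyphenyl)tetrahydrofuran-4,4-dicarboxylate F4. LiCl in wet DMSO at 150 °C followed by NaOEt equilibration would leave ethyl (2R,3R,4S)-3-[(tert-butyldiphenylsilyl)oxymethyl]-2-(3,4-dimethoxyphenyl)tetrahydrofuran-4-carboxylate F5. Me(MeO)NH·HCl with iPrMgCl would convert it into (2R,3R,4S)-3-[(tert-butyldiphenylsilyl)oxymethyl]-2-(3,4-dimethoxyphenyl)-N-methoxy-N-methyltetrahydrofuran-4-carboxamide F6. Addition of 3,4,5-trimethoxyphenylmagnesium bromide would then give 11.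

Second, step 2. Iminium formation from the electron-rich enal may be slow, bromine may be transferred from 2 to the amine catalyst, or the amine may reopen the formyl cyclopropane by a retro-Michael path. The fallback builds the cyclopropane by carbene transfer instead. It sets out from 1 and 3 and returns at 6, bypassing steps 1 to 4.

- Diazo transfer to 1 (p-acetamidobenzenesulfonyl azide, Et3N, MeCN) would give ethyl 2-diazo-3-oxo-3-(3,4,5-trimethoxyphenyl)propanoate F7.
- Luche reduction of 3 (NaBH4, CeCl3·7H2O, MeOH) would give (E)-3-(3,4-dimethoxyphenyl)prop-2-en-1-ol F8, silylated to (E)-tert-butyl{[3-(3,4-dimethoxyphenyl)prop-2-en-1-yl]oxy}diphenylsilane F9.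
- Rh2(NTTL)4-catalysed cyclopropanation of F9 with F7 would then give 6, the E alkene fixing the trans relation. The sense of induction is not predicted here, so the Rh2(NTTL)4 antipode that gives 6 would be chosen once it has been assigned.

Third, step 6. At 120 °C the C4 enolate may expel the ring oxygen (retro-oxa-Michael opening of the oxolane), and the silyl ether may be lost. The fallback separates ester cleavage from decarboxylation and runs both at lower temperature. It sets out from 9 and returns at 11. Me3SnOH in 1,2-dichloroethane at 80 °C would hydrolyse the ester to (2R,3R,4R)-3-[(tert-butyldiphenylsilyl)oxymethyl]-2-(3,4-dimethoxyphenyl)-4-(3,4,5-trimethoxybenzoyl)tetrahydrofuran-4-carboxylic acid F10. This β-keto acid should lose CO2 on gentle warming in toluene, and brief K2CO3/MeOH equilibration would give 11.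

**Further compounds**

F1 | step 5 | diethyl (2S,3R)-2-(3,4-dimethoxyphenyl)-3-formylcyclopropane-1,1-dicarboxylate | COc1ccc([C@@H]2[C@@H](C=O)C2(C(=O)OCC)C(=O)OCC)cc1OC
F2 | step 5 | diethyl (2S,3R)-2-(3,4-dimethoxyphenyl)-3-(hydroxymethyl)cyclopropane-1,1-dicarboxylate | COc1ccc([C@@H]2[C@@H](CO)C2(C(=O)OCC)C(=O)OCC)cc1OC
F3 | step 5 | diethyl (2S,3R)-3-[(tert-butyldiphenylsilyl)oxymethyl]-2-(3,4-dimethoxyphenyl)cyclopropane-1,1-dicarboxylate | COc1ccc([C@@H]2[C@@H](CO[Si](c3ccccc3)(c4ccccc4)C(C)(C)C)C2(C(=O)OCC)C(=O)OCC)cc1OC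
F4 | step 5 | diethyl (2R,3R)-3-[(tert-butyldiphenylsilyl)oxymethyl]-2-(3,4-dimethoxyphenyl)tetrahydrofuran-4,4-dicarboxylate | COc1ccc([C@@H]2OCC(C(=O)OCC)(C(=O)OCC)[C@@H]2CO[Si](c3ccccc3)(c4ccccc4)C(C)(C)C)cc1OC
F5 | step 5 | ethyl (2R,3R,4S)-3-[(tert-butyldiphenylsilyl)oxymethyl]-2-(3,4-dimethoxyphenyl)tetrahydrofuran-4-carboxylate | COc1ccc([C@@H]2OC[C@@H](C(=O)OCC)[C@@H]2CO[Si](c3ccccc3)(c4ccccc4)C(C)(C)C)cc1OC
F6 | step 5 | (2R,3R,4S)-3-[(tert-butyldiphenylsilyl)oxymethyl]-2-(3,4-dimethoxyphenyl)-N-methoxy-N-methyltetrahydrofuran-4-carboxamide | COc1ccc([C@@H]2OC[C@@H](C(=O)N(C)OC)[C@@H]2CO[Si](c3ccccc3)(c4ccccc4)C(C)(C)C)cc1OC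
F7 | step 2 | ethyl 2-diazo-3-oxo-3-(3,4,5-trimethoxyphenyl)propanoate | CCOC(=O)C(=[N+]=[N-])C(=O)c1cc(OC)c(OC)c(OC)c1
F8 | step 2 | (E)-3-(3,4-dimethoxyphenyl)prop-2-en-1-ol | COc1ccc(/C=C/CO)cc1OC
F9 | step 2 | (E)-tert-butyl{[3-(3,4-dimethoxyphenyl)prop-2-en-1-yl]oxy}diphenylsilane | COc1ccc(/C=C/CO[Si](c2ccccc2)(c3ccccc3)C(C)(C)C)cc1OC
F10 | step 6 | (2R,3R,4R)-3-[(tert-butyldiphenylsilyl)oxymethyl]-2-(3,4-dimethoxyphenyl)-4-(3,4,5-trimethoxybenzoyl)tetrahydrofuran-4-carboxylic acid | COc1ccc([C@@H]2OC[C@](C(=O)c3cc(OC)c(OC)c(OC)c3)(C(O)=O)[C@@H]2CO[Si](c4ccccc4)(c5ccccc5)C(C)(C)C)cc1OC
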